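**Proposed synthesis of 3,5-dihydroxy-6,7,8,4'-tetramethoxyflavone 14 by Friedel–Crafts closure of ring C at the only free carbon of ring A**

## The problem

Target 14 is a flavonol whose ring A is substituted at every carbon (5-OH; 6-, 7- and 8-OMe), whose ring C carries the 3-hydroxyl and the C4 carbonyl, and whose C2 bears the 4-methoxyphenyl ring B. It has no stereocentre: C2 and C3 are stereogenic only while ring C is saturated, and both are flattened when ring C is aromatised, so neither has to control anything. The tasks are therefore regiochemical: ring A must be joined to the three-carbon unit at O1–C8a and at C4–C4a, the C3 oxygen must be in place, and O5 alone of the four ring A oxygens must end up free. Several features are fragile: the pentaoxygenated ring A is easily oxidised and nucleophilic at any free carbon, a 4-methoxybenzylic C–O bond in a saturated precursor ionises readily in acid, 3-hydroxyflavanones ring-open and rearrange in base, and contiguous methoxyls can be over-cleaved by Lewis acids. The enabling feature is that a 2,3,4,5-tetramethoxyphenyl ether has exactly one ring carbon bearing hydrogen, and that carbon is the future C4a. It lies ortho to the ether oxygen (future O1), ortho to the methoxyl that becomes O5 and para to the future C7 methoxyl, so an acyl electrophile has a single, strongly activated site. Once C4 is attached there, the C5 methoxyl sits peri to the carbonyl and is the only methyl ether that can be cleaved through a six-membered chelate, which settles the differentiation of O5.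

## Retrosynthesis

**14 from 12 (O5–CH3).** The last cut is the methyl–oxygen bond at C5, leading back to the pentamethyl compound 12. This is preferred over carrying O5 under a different protecting group, which would require a differentially protected pentaoxygenated phenol and several extra steps. The forward reaction must cleave one of five methyl ethers; chelation between the C4 carbonyl and O5 (boron chelate 13) is expected to provide that selectivity.

**12 from 11 (C2–C3 unsaturation).** Adding two hydrogens across C2–C3 gives the trans-3-hydroxyflavanone 11. With ring C saturated, the ring can be closed from an sp3 acid that already holds the O1–C2 ether and the C3 oxygen. A cut at O1–C2 with oxidative ring closure of an open-chain enone would need ring A acylated first, and Algar–Flynn–Oyamada closures are known to turn to the five-membered ring when the 6' position is substituted, as it is here. The forward step is the classical dehydrogenation of a dihydroflavonol, which also erases both stereocentres.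

**11 from 8 (C4–C4a, the key cut).** Cutting the aryl–carbonyl bond opens ring C to the hydroxy acid 8. Among the possible ring C bonds this one is chosen because the aryl ether of 8 has a single C–H, exactly at the carbon to be acylated, so regiochemistry is fixed by constitution. Forming O1–C8a instead would require a nucleophilic substitution or coupling on a very electron-rich, fully substituted arene. Activation as the mixed trifluoroacetic anhydride 9, which also masks the α-hydroxyl of the acid (the future C3–OH), should lead through the trifluoroacetate 10 to 11. The forward reaction must acylate faster than the 4-methoxybenzylic ether ionises.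

**8 from 7, and 7 from 5 + 6 (benzylic C–O bond).** Acid 8 comes from its methyl ester 7 by hydrolysis. Cutting the benzylic C–O bond of 7 gives phenol 5 and the commercial trans-glycidate 6, whose epoxide supplies both the electrophilic benzylic carbon and the C3 oxygen. Acid-promoted openings are avoided. A Lewis acid would generate a 4-methoxybenzylic cation next to the most nucleophilic arene carbon of the whole route, the free position of 5, and would also invite rearrangement of 6. Base-catalysed phenolysis is chosen instead: the phenoxide is an oxygen nucleophile, the benzylic carbon of 3-arylglycidates is the usual site of attack, and inversion there should give one diastereomer, (2R*,3R*)-7. Two small fragments replace a heavily substituted ether.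

**5 from 3 from 1 (C–O bond at the future C8a).** Phenol 5 is traced through its formate 4 to aldehyde 3, and 3 through the α-chloro ether 2 to the symmetrical arene 1. The two free positions of 1 are equivalent, so formylation can give only one aldehyde, and peracid oxidation converts the formyl carbon into the phenolic oxygen. All four methoxyls of ring A are bought with 1.

## Roads not taken

**Alternative 1:** Ring A is introduced as an aryne, cutting O1–C8a and C4–C4a at once.
- Forward key step: CsF-induced elimination from 2,3,4,5-tetramethoxy-6-(trimethylsilyl)phenyl triflate A3 releases 3,4,5,6-tetramethoxybenzyne A2. The carboxylate oxygen of (Z)-2-(benzyloxy)-3-(4-methoxyphenyl)acrylic acid A4 adds to one aryne carbon, and the acyl group then shifts from oxygen to the neighbouring carbon. The product is the ortho-hydroxyaryl ketone A1, with no ring closed. Oxidative O1–C2 closure would give the 3-benzyloxyflavone A5, and one BCl3 treatment could remove the benzyl group and the C5 methyl group to give 14.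
- Merits: the aryne A2 is symmetrical, so the insertion has no regiochemical issue; two ring A bonds form in one operation; no acid-labile sp3 benzylic ether ever appears.
- Weak points: A3 is a hexasubstituted benzene that has to be built from phenol 5 by halogenation, silylation, silyl migration and triflation. The aryne is flanked by two methoxyls, and acyl transfer to carbon must outrun protonation of the aryl anion. A4 needs its own preparation.
- Comparison: this road is more convergent and avoids the chosen plan's most delicate functional group. It costs roughly ten operations against seven, and its key step is less secure than an intramolecular acylation at a single activated C–H.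

**Alternative 2:** Ring A itself is disconnected and grown on a preformed pyranone.
- Forward key step: halogen–lithium exchange on 3-(benzyloxy)-5-bromo-2-(4-methoxyphenyl)-4H-pyran-4-one A8 and addition to dimethyl squarate A9 would give the 4-hydroxycyclobutenone A7. Heated in xylene, A7 should undergo electrocyclic opening of the four-membered ring and closure onto the pyranone carbon that bears hydrogen (C8–C8a). Enolisation then gives the 5,8-hydroquinone A6. Methylation of the non-chelated C8 hydroxyl and hydrogenolysis of the benzyl ether would complete 14.
- Merits: O5 emerges as a free, chelated hydroxyl, so no selective demethylation is needed; the oxygen pattern of ring A is set unambiguously by A9. In this respect it is better than the chosen plan.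
- Weak points: A8 needs a multistep synthesis. Lithiation of A8 is delicate because the pyranone carbonyl is itself an electrophile. A6 is an air-sensitive hydroquinone, and O8 must be methylated without touching O5. The route rebuilds a ring that is commercially available intact as 1.
- Comparison: the chosen plan sets a shorter sequence, purchasable ring A and no organolithium or hydroquinone handling against the one advantage of a free O5.

**Alternative 3:** Ring C is assembled from three components, cutting C4a–C4, C4–C3 and O1–C2.
- Forward key step: 2-iodo-3,4,5,6-tetramethoxyphenol A11, one iodination away from 5, would be united with carbon monoxide A13 and 4-ethynylanisole A12 by PdCl2(PPh3)2 in diethylamine. Carbonylative alkynylation is followed by 6-endo addition of the phenolic oxygen to the triple bond, giving the flavone A10. Hydroxylation at C3 would then give 12, and the final demethylation is shared with the chosen plan.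
- Merits: highly convergent and catalytic, three bonds in one step, and about one step shorter on paper than the chosen plan.
- Weak points: oxidative addition of zerovalent palladium into the iodide of A11, flanked by two oxygen substituents on a pentaoxygenated ring, is slow. Direct coupling without uptake of A13 and 5-exo ring closure compete. The C3 oxygen is missing from A10 and has to be added by a separate C–H oxidation of an electron-rich flavone.
- Comparison: this road wins on step count and convergence. The chosen plan sets against it that the C3 oxygen is carried from the glycidate, that ring C can close only in the six-membered sense at the only free carbon, and that no carbon monoxide, transition metal or late enolate oxidation is needed.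

Key step: step 5

Remark: 14 is achiral, so racemic 6 is used. Descriptors with asterisks denote racemates, each SMILES shows one enantiomer, and 1 and 6 are taken as purchasable.

## Route

Step 1
Reactants: 1 1,2,3,4-tetramethoxybenzene
Product: 3 2,3,4,5-tetramethoxybenzaldehyde, via 1-[chloro(methoxy)methyl]-2,3,4,5-tetramethoxybenzene 2 (not isolated)
Conditions: Cl2CHOMe, TiCl4, CH2Cl2, −10 °C→0 °C; then ice/H2O
Reagents that add atoms: dichloromethyl methyl ether, COC(Cl)Cl; water, O
Why: Rieche formylation; the two free positions of 1 are equivalent and each is para to a methoxyl, so a single aldehyde should result after hydrolysis of the α-chloro ether 2 on work-up.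

Step 2
Reactants: 3 2,3,4,5-tetramethoxybenzaldehyde
Product: 5 2,3,4,5-tetramethoxyphenol, via 2,3,4,5-tetramethoxyphenyl formate 4 (not isolated)
Conditions: mCPBA, CH2Cl2, 0 °C→rt; then HCl (cat.), MeOH, rt
Reagents that add atoms: 3-chloroperoxybenzoic acid (mCPBA), OOC(=O)c1cccc(Cl)c1
Why: Dakin-type Baeyer–Villiger oxidation; the electron-rich aryl group migrates in the peracid adduct to give formate 4, which acid-catalysed methanolysis converts into the phenol without exposing it to base and air.

Step 3
Reactants: 5 2,3,4,5-tetramethoxyphenol; 6 methyl (2R*,3S*)-3-(4-methoxyphenyl)oxirane-2-carboxylate (trans glycidate, racemic)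
Product: 7 methyl (2R*,3R*)-2-hydroxy-3-(4-methoxyphenyl)-3-(2,3,4,5-tetramethoxyphenoxy)propanoate (racemic)
Conditions: Cs2CO3 (0.2 equiv), DMF, 50 °C
Reagents that add atoms: none
Why: Base-catalysed phenolysis of an epoxide by SN2 attack of the phenoxide at the benzylic carbon, the usual site of opening of 3-arylglycidates by heteroatom nucleophiles; inversion there sets the (2R*,3R*) relative configuration, and the absence of any acid excludes Friedel–Crafts alkylation at the free carbon of 5 and Meinwald rearrangement of 6.

Step 4
Reactants: 7 methyl (2R*,3R*)-2-hydroxy-3-(4-methoxyphenyl)-3-(2,3,4,5-tetramethoxyphenoxy)propanoate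
Product: 8 (2R*,3R*)-2-hydroxy-3-(4-methoxyphenyl)-3-(2,3,4,5-tetramethoxyphenoxy)propanoic acid (racemic)
Conditions: LiOH·H2O, THF/H2O (3:1), 0 °C→rt; then 1 M HCl to pH 3
Reagents that add atoms: lithium hydroxide, [Li+].[OH-]
Why: Ester saponification under mild conditions; acyl–oxygen cleavage leaves both stereocentres and the aryl ether untouched, and any transesterified material from step 3 converges on the same acid.

Step 5
Reactants: 8 (2R*,3R*)-2-hydroxy-3-(4-methoxyphenyl)-3-(2,3,4,5-tetramethoxyphenoxy)propanoic acid
Product: 11 (2R*,3R*)-3-hydroxy-5,6,7,8-tetramethoxy-2-(4-methoxyphenyl)chroman-4-one (trans; racemic), via the O-trifluoroacetyl mixed anhydride 9 (not isolated), via the flavanone 3-trifluoroacetate 10 (not isolated)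
Conditions: TFAA (3 equiv), CH2Cl2, 0 °C→rt; then MeOH, rt; aq. NaHCO3 work-up
Reagents that add atoms: none
Why: Intramolecular Friedel–Crafts acylation of a 3-aryloxypropanoic acid, the standard entry to chroman-4-ones, run here through a mixed carboxylic–trifluoroacetic anhydride. TFAA acylates both the carboxyl group and the α-hydroxyl of the acid (the future C3–OH) to give 9, in which the hydroxyl is masked and cannot lactonise or oligomerise. Loss of trifluoroacetate from the activated carboxyl carbon gives an acylium-type electrophile that is attacked by the only hydrogen-bearing carbon of ring A (future C4a); rearomatisation gives 10, and methanol cleaves its trifluoroacetate on quenching to release 11. Ring C closes in a 6-exo-trig mode, with the carbonyl oxygen outside the new ring made of O1, C2, C3, C4, C4a and C8a. No stereocentre is created: C2 and C3 come from 8, and their relative configuration places aryl and hydroxyl trans (diequatorial), which is also the favoured arrangement should C3 equilibrate through the enol. Regioselectivity is fixed by constitution, since ring A offers no other C–H and closure onto ring B would give a five-membered ring at a carbon meta to its methoxyl; the attacked carbon is activated by an ortho ether oxygen, an ortho methoxyl and a para methoxyl, so no Lewis acid is needed. The selectivity that has to be secured is acylation ahead of ionisation of the 4-methoxybenzylic C–O bond; the adjacent carbon carries a trifluoroacetoxy group and the acyl group, both of which destabilise a benzylic cation, and the reaction is run cold without added strong acid.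

Step 6
Reactants: 11 (2R*,3R*)-3-hydroxy-5,6,7,8-tetramethoxy-2-(4-methoxyphenyl)chroman-4-one
Product: 12 3-hydroxy-5,6,7,8-tetramethoxy-2-(4-methoxyphenyl)-4H-chromen-4-one
Conditions: I2, KOAc, AcOH, reflux
Reagents that add atoms: none
Why: Classical iodine–potassium acetate dehydrogenation of a dihydroflavonol; the ketone enolises toward C3, the enediol is iodinated and loses HI, and the resulting α-dicarbonyl tautomerises at C2–H into the aromatic 3-hydroxychromone, with KOAc buffering the HI so that the methyl ethers should survive.

Step 7
Reactants: 12 3-hydroxy-5,6,7,8-tetramethoxy-2-(4-methoxyphenyl)-4H-chromen-4-one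
Product: 14 3,5-dihydroxy-6,7,8-trimethoxy-2-(4-methoxyphenyl)-4H-chromen-4-one, via the bis(dichloroboryl) chelate 13 (not isolated)
Conditions: BCl3 (3 equiv), CH2Cl2, −78 °C→0 °C; then H2O/MeOH
Reagents that add atoms: none
Why: Chelation-controlled ether cleavage, the standard selective 5-O-demethylation of polymethoxyflavones; boron held between the C4 carbonyl oxygen and the peri C5 methoxyl activates only that methyl group toward chloride (loss of CH3Cl), the 3-hydroxyl is tied up as a dichloroboryl ether in 13 (hence the excess), and hydrolysis releases 14 while the low temperature should spare the 6-, 7-, 8- and 4'-methoxyls.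

## Compound list

1 | 1,2,3,4-tetramethoxybenzene | COc1ccc(OC)c(OC)c1OC | starting material
2 | 1-[chloro(methoxy)methyl]-2,3,4,5-tetramethoxybenzene | COC(Cl)c1cc(OC)c(OC)c(OC)c1OC | intermediate
3 | 2,3,4,5-tetramethoxybenzaldehyde | COc1cc(C=O)c(OC)c(OC)c1OC | intermediate
4 | 2,3,4,5-tetramethoxyphenyl formate | COc1cc(OC=O)c(OC)c(OC)c1OC | intermediate
5 | 2,3,4,5-tetramethoxyphenol | COc1cc(O)c(OC)c(OC)c1OC | intermediate
6 | methyl (2R*,3S*)-3-(4-methoxyphenyl)oxirane-2-carboxylate (trans, racemic) | COC(=O)[C@@H]1O[C@H]1c1ccc(OC)cc1 | starting material
7 | methyl (2R*,3R*)-2-hydroxy-3-(4-methoxyphenyl)-3-(2,3,4,5-tetramethoxyphenoxy)propanoate (racemic) | COc1ccc([C@@H](Oc2cc(OC)c(OC)c(OC)c2OC)[C@@H](O)C(=O)OC)cc1 | intermediate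
8 | (2R*,3R*)-2-hydroxy-3-(4-methoxyphenyl)-3-(2,3,4,5-tetramethoxyphenoxy)propanoic acid (racemic) | COc1ccc([C@@H](Oc2cc(OC)c(OC)c(OC)c2OC)[C@@H](O)C(=O)O)cc1 | intermediate
9 | (2R*,3R*)-3-(4-methoxyphenyl)-3-(2,3,4,5-tetramethoxyphenoxy)-2-(trifluoroacetoxy)propanoic trifluoroacetic anhydride (racemic) | COc1ccc([C@@H](Oc2cc(OC)c(OC)c(OC)c2OC)[C@@H](OC(=O)C(F)(F)F)C(=O)OC(=O)C(F)(F)F)cc1 | intermediate
10 | (2R*,3R*)-5,6,7,8-tetramethoxy-2-(4-methoxyphenyl)-4-oxochroman-3-yl trifluoroacetate (trans, racemic) | COc1ccc([C@H]2Oc3c(OC)c(OC)c(OC)c(OC)c3C(=O)[C@@H]2OC(=O)C(F)(F)F)cc1 | intermediate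
11 | (2R*,3R*)-3-hydroxy-5,6,7,8-tetramethoxy-2-(4-methoxyphenyl)chroman-4-one (trans, racemic) | COc1ccc([C@H]2Oc3c(OC)c(OC)c(OC)c(OC)c3C(=O)[C@@H]2O)cc1 | intermediate
12 | 3-hydroxy-5,6,7,8-tetramethoxy-2-(4-methoxyphenyl)-4H-chromen-4-one | COc1ccc(-c2oc3c(OC)c(OC)c(OC)c(OC)c3c(=O)c2O)cc1 | intermediate
13 | 3,5-bis(dichloroboryloxy)-6,7,8-trimethoxy-2-(4-methoxyphenyl)-4H-chromen-4-one | COc1ccc(-c2oc3c(OC)c(OC)c(OC)c(OB(Cl)Cl)c3c(=O)c2OB(Cl)Cl)cc1 | intermediate
14 | 3,5-dihydroxy-6,7,8-trimethoxy-2-(4-methoxyphenyl)-4H-chromen-4-one (3,5-dihydroxy-6,7,8,4'-tetramethoxyflavone) | COc1ccc(-c2oc3c(OC)c(OC)c(OC)c(O)c3c(=O)c2O)cc1 | target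

## Step count and risks

Total step count: 7. Longest linear sequence: 7 steps (1 to 14); glycidate 6 enters at step 3.

**Step 5 (key step).**
- Risk: the ether may fragment by ionisation of the 4-methoxybenzylic C–O bond under the trifluoroacetic acid that the activation liberates. This becomes likely if ring closure is slowed by the electron-withdrawing α-trifluoroacetoxy group. Trifluoroacetylation of the free ring carbon by excess anhydride is a second possible diversion.
- Fallback, from 8 back to 11: the hydroxyl is acetylated (Ac2O, pyridine) to give (2R*,3R*)-2-acetoxy-3-(4-methoxyphenyl)-3-(2,3,4,5-tetramethoxyphenoxy)propanoic acid F1. Oxalyl chloride with catalytic DMF converts it into (2R*,3R*)-2-acetoxy-3-(4-methoxyphenyl)-3-(2,3,4,5-tetramethoxyphenoxy)propanoyl chloride F2. This preformed acyl chloride is cyclised with SnCl4 in CH2Cl2 at −78 °C, where the only protic acid is the HCl released by the acylation itself, to (2R*,3R*)-5,6,7,8-tetramethoxy-2-(4-methoxyphenyl)-4-oxochroman-3-yl acetate F3. HCl-catalysed methanolysis of the acetate returns the route to 11.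

**Step 3.**
- Risk: regiocontrol may erode through attack at the carbon next to the ester. The ortho-substituted phenoxide may also open the epoxide slowly, giving transesterification and base-induced decomposition of the glycidate time to compete.
- Fallback, from 5 back to 7: the ether is made by redox condensation on an alcohol instead of epoxide opening. Methyl (E)-3-(4-methoxyphenyl)acrylate F4 is dihydroxylated (OsO4 cat., NMO) to methyl (2R*,3S*)-2,3-dihydroxy-3-(4-methoxyphenyl)propanoate F5. Mitsunobu coupling of F5 with 5 (PPh3, DIAD, THF, 0 °C) should occur at the more reactive benzylic hydroxyl with inversion and deliver 7 directly.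

**Step 7.**
- Risk: cleavage may continue to the C6 or C7 methoxyl once the 5-O-boron chelate has formed. Conversely, the reaction may stall because the 3-O-boron chelate occupies the carbonyl oxygen that is needed to direct cleavage at C5.
- Fallback, from 12 to 14: the competing chelating group is masked first. Acetylation (Ac2O, pyridine) gives 5,6,7,8-tetramethoxy-2-(4-methoxyphenyl)-4-oxo-4H-chromen-3-yl acetate F6. AlCl3 in MeCN then has only the C4 carbonyl/C5 methoxyl site to bind and should give 5-hydroxy-6,7,8-trimethoxy-2-(4-methoxyphenyl)-4-oxo-4H-chromen-3-yl acetate F7. Brief K2CO3/MeOH treatment and acidification removes the enol acetate to give 14.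

**Step 6.**
- Risk: enolisation toward C3 may be slow beside the peri methoxyl, and prolonged reflux with HI present risks partial ether cleavage or reductive loss of the C3 oxygen.
- Fallback, from 11 back to 12: the alcohol is oxidised directly instead of halogenating the enol. Dess–Martin periodinane in CH2Cl2 should give 5,6,7,8-tetramethoxy-2-(4-methoxyphenyl)chromane-3,4-dione F8, which enolises at C2–H on work-up or with a trace of base to 12.

## Further compounds

F1 | step 5 | (2R*,3R*)-2-acetoxy-3-(4-methoxyphenyl)-3-(2,3,4,5-tetramethoxyphenoxy)propanoic acid | COc1ccc([C@@H](Oc2cc(OC)c(OC)c(OC)c2OC)[C@@H](OC(C)=O)C(=O)O)cc1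
F2 | step 5 | (2R*,3R*)-2-acetoxy-3-(4-methoxyphenyl)-3-(2,3,4,5-tetramethoxyphenoxy)propanoyl chloride | COc1ccc([C@@H](Oc2cc(OC)c(OC)c(OC)c2OC)[C@@H](OC(C)=O)C(=O)Cl)cc1
F3 | step 5 | (2R*,3R*)-5,6,7,8-tetramethoxy-2-(4-methoxyphenyl)-4-oxochroman-3-yl acetate | COc1ccc([C@H]2Oc3c(OC)c(OC)c(OC)c(OC)c3C(=O)[C@@H]2OC(C)=O)cc1
F4 | step 3 | methyl (E)-3-(4-methoxyphenyl)acrylate | COC(=O)/C=C/c1ccc(OC)cc1
F5 | step 3 | methyl (2R*,3S*)-2,3-dihydroxy-3-(4-methoxyphenyl)propanoate | COc1ccc([C@H](O)[C@@H](O)C(=O)OC)cc1
F6 | step 7 | 5,6,7,8-tetramethoxy-2-(4-methoxyphenyl)-4-oxo-4H-chromen-3-yl acetate | COc1ccc(-c2oc3c(OC)c(OC)c(OC)c(OC)c3c(=O)c2OC(C)=O)cc1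
F7 | step 7 | 5-hydroxy-6,7,8-trimethoxy-2-(4-methoxyphenyl)-4-oxo-4H-chromen-3-yl acetate | COc1ccc(-c2oc3c(OC)c(OC)c(OC)c(O)c3c(=O)c2OC(C)=O)cc1
F8 | step 6 | 5,6,7,8-tetramethoxy-2-(4-methoxyphenyl)chromane-3,4-dione (racemic) | COc1ccc([C@H]2Oc3c(OC)c(OC)c(OC)c(OC)c3C(=O)C2=O)cc1
A1 | alternative 1 | (Z)-2-(benzyloxy)-1-(2-hydroxy-3,4,5,6-tetramethoxyphenyl)-3-(4-methoxyphenyl)prop-2-en-1-one | COc1ccc(/C=C(\OCc2ccccc2)C(=O)c2c(O)c(OC)c(OC)c(OC)c2OC)cc1
A2 | alternative 1 | 3,4,5,6-tetramethoxybenzyne | COC1=C(OC)C(OC)=C(OC)C#C1
A3 | alternative 1 | 2,3,4,5-tetramethoxy-6-(trimethylsilyl)phenyl trifluoromethanesulfonate | COc1c(OC)c(OC)c(OC)c([Si](C)(C)C)c1OS(=O)(=O)C(F)(F)F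
A4 | alternative 1 | (Z)-2-(benzyloxy)-3-(4-methoxyphenyl)acrylic acid | COc1ccc(/C=C(\OCc2ccccc2)C(=O)O)cc1
A5 | alternative 1 | 3-(benzyloxy)-5,6,7,8-tetramethoxy-2-(4-methoxyphenyl)-4H-chromen-4-one | COc1ccc(-c2oc3c(OC)c(OC)c(OC)c(OC)c3c(=O)c2OCc2ccccc2)cc1
A6 | alternative 2 | 3-(benzyloxy)-5,8-dihydroxy-6,7-dimethoxy-2-(4-methoxyphenyl)-4H-chromen-4-one | COc1ccc(-c2oc3c(O)c(OC)c(OC)c(O)c3c(=O)c2OCc2ccccc2)cc1
A7 | alternative 2 | 4-[5-(benzyloxy)-6-(4-methoxyphenyl)-4-oxo-4H-pyran-3-yl]-4-hydroxy-2,3-dimethoxycyclobut-2-en-1-one | COC1=C(OC)C(O)(c2coc(-c3ccc(OC)cc3)c(OCc3ccccc3)c2=O)C1=O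
A8 | alternative 2 | 3-(benzyloxy)-5-bromo-2-(4-methoxyphenyl)-4H-pyran-4-one | COc1ccc(-c2occ(Br)c(=O)c2OCc2ccccc2)cc1
A9 | alternative 2 | dimethyl squarate (3,4-dimethoxycyclobut-3-ene-1,2-dione) | COC1=C(OC)C(=O)C1=O
A10 | alternative 3 | 5,6,7,8-tetramethoxy-2-(4-methoxyphenyl)-4H-chromen-4-one | COc1ccc(-c2cc(=O)c3c(OC)c(OC)c(OC)c(OC)c3o2)cc1
A11 | alternative 3 | 2-iodo-3,4,5,6-tetramethoxyphenol | COc1c(O)c(I)c(OC)c(OC)c1OC
A12 | alternative 3 | 4-ethynylanisole | COc1ccc(C#C)cc1
A13 | alternative 3 | carbon monoxide | [C-]#[O+]
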